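**Retrosynthetic overview**
1. Feature: upper C4 is a diarylmethine carbon bonded to ring A at C4a (whose neighbour C8a carries O1) and to ring D at C8. The unit C4–C4a–C8a–O1 is therefore a masked o-quinone methide, and the trans,trans triad C2/C3/C4 corresponds to syn addition of H and OH to a C2=C3 enol ether from the face away from ring D.
2. Late disconnections: ten benzyl ethers (hydrogenolysis), then C2–H and C3–OH (hydroboration–oxidation of a 4-(epicatechin-8-yl)flav-2-ene), then C2=C3 (loss of acetamide from a 2-acetamidochroman).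
3. Key disconnection: C3–C4 and O1–C2 of ring C, a chiral phosphoric acid catalysed formal [4+2] between the N-acetyl enamide of 3,4,5-tris(benzyloxy)acetophenone (ring B, C2, C3) and an o-quinone methide that already carries the lower flavan.
4. The quinone methide precursor arises from C4–C8 bond formation between 8-lithiated penta-O-benzylepicatechin and a dibenzylated, monosilylated 2,4,6-trihydroxybenzaldehyde (ring A, C4).
5. Ring order: rings D, E and F are bought in (−)-epicatechin, rings A and B are bought as arenes, and ring C is the only ring built, in the key step.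

Key step: step 13

Assumption: the (R) antipode of the phosphoric acid is taken as the one whose facial preference coincides with that of the epicatechin-8-yl group and leads to 4S. If a test reaction shows the opposite sense, the (S) antipode is used and nothing else changes.

Step 1
Reactants: 1 (−)-epicatechin
Product: 2 5,7,3',4'-tetra-O-benzylepicatechin (2R,3R; 3-OH free)
Conditions: BnBr, K2CO3, DMF, 0 °C to rt, argon
Reagents that add atoms: benzyl bromide, BrCc1ccccc1
Why: Williamson ether synthesis: carbonate ionises only the four phenols, so the secondary 3-OH stays free, and the cold, oxygen-free medium holds back C-benzylation and the base-induced opening of ring F that would epimerise C2, so 2R,3R is carried through.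

Step 2
Reactants: 2 5,7,3',4'-tetra-O-benzylepicatechin
Product: 3 3,5,7,3',4'-penta-O-benzylepicatechin
Conditions: NaH, BnBr, n-Bu4NI (cat.), THF/DMF, 0 °C to rt
Reagents that add atoms: benzyl bromide, BrCc1ccccc1
Why: Williamson ether synthesis on the sodium alkoxide of the 3-OH; with all phenols capped ring F can no longer open, so the strong base is safe for both stereocentres.

Step 3
Reactants: 3 3,5,7,3',4'-penta-O-benzylepicatechin
Product: 4 8-bromo-3,5,7,3',4'-penta-O-benzylepicatechin
Conditions: N-bromosuccinimide (1 equiv), CH2Cl2, −78 °C to 0 °C, dark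
Reagents that add atoms: N-bromosuccinimide, O=C1CCC(=O)N1Br
Why: Electrophilic aromatic bromination: ring D with three oxygen donors is far more reactive than ring E or the benzyl groups, and C8 is the established site of attack in 5,7-di-O-benzylflavan-3-ol ethers with one equivalent of reagent at low temperature, which fixes the later interflavan link at C8.

Step 4
Reactants: 5 2,4,6-trihydroxybenzaldehyde
Product: 6 2,4-bis(benzyloxy)-6-hydroxybenzaldehyde
Conditions: BnBr (2 equiv), K2CO3, DMF, rt
Reagents that add atoms: benzyl bromide, BrCc1ccccc1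
Why: Williamson ether synthesis under stoichiometric control: the para OH and one ortho OH are alkylated, after which the last ortho OH is locked in a hydrogen bond to the formyl oxygen and is too poorly nucleophilic to compete for the limiting bromide.

Step 5
Reactants: 6 2,4-bis(benzyloxy)-6-hydroxybenzaldehyde
Product: 7 2,4-bis(benzyloxy)-6-(tert-butyldimethylsilyloxy)benzaldehyde
Conditions: TBSCl, imidazole, DMAP (cat.), DMF, rt
Reagents that add atoms: tert-butyldimethylsilyl chloride, CC(C)(C)[Si](C)(C)Cl
Why: Imidazole-promoted silylation of the phenol; a silyl ether is chosen because fluoride is the only deprotection medium that the very acid-labile benzhydrol made next will tolerate.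

Step 6
Reactants: 4 8-bromo-3,5,7,3',4'-penta-O-benzylepicatechin; 7 2,4-bis(benzyloxy)-6-(tert-butyldimethylsilyloxy)benzaldehyde
Product: 9 [2,4-bis(benzyloxy)-6-(tert-butyldimethylsilyloxy)phenyl](3,5,7,3',4'-penta-O-benzylepicatechin-8-yl)methanol (carbinol epimers), via aryllithium 8 (not isolated)
Conditions: n-BuLi, THF, −78 °C; then 7, −78 to −40 °C; then aq NH4Cl
Reagents that add atoms: none
Why: Bromine–lithium exchange followed by 1,2-addition of the aryllithium to the aldehyde makes the C4–C8 bond exactly where the bromine stood; the carbinol centre forms without control, which is irrelevant because it is planarised in step 13, and a possible O-to-O silyl shift in the alkoxide is harmless because step 7 removes silicon from either oxygen.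

Step 7
Reactants: 9 silylated benzhydrol
Product: 10 [2,4-bis(benzyloxy)-6-hydroxyphenyl](3,5,7,3',4'-penta-O-benzylepicatechin-8-yl)methanol (o-hydroxybenzhydrol; carbinol epimers)
Conditions: n-Bu4NF, AcOH, THF, 0 °C; purification on amine-washed silica
Reagents that add atoms: none
Why: Fluoride-induced cleavage of the silyl ether, buffered with acetic acid so that no free phenoxide expels the benzylic oxygen prematurely; benzyl ethers and the lower stereocentres are inert.

Step 8
Reactants: 11 methyl gallate
Product: 12 methyl 3,4,5-tris(benzyloxy)benzoate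
Conditions: BnBr, K2CO3, DMF, 60 °C
Reagents that add atoms: benzyl bromide, BrCc1ccccc1
Why: Williamson ether synthesis on the three phenols; the methyl ester is untouched by carbonate in DMF.

Step 9
Reactants: 12 methyl 3,4,5-tris(benzyloxy)benzoate
Product: 13 3,4,5-tris(benzyloxy)-N-methoxy-N-methylbenzamide
Conditions: MeNH(OMe)·HCl, i-PrMgCl, THF, −20 to 0 °C; then 1 M HCl
Reagents that add atoms: N,O-dimethylhydroxylamine hydrochloride, CNOC.Cl
Why: Weinreb amide synthesis by direct aminolysis of the ester with the chloromagnesium amide made in the flask, which saves a separate saponification and coupling.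

Step 10
Reactants: 13 3,4,5-tris(benzyloxy)-N-methoxy-N-methylbenzamide
Product: 14 3,4,5-tris(benzyloxy)acetophenone
Conditions: MeMgBr, THF, 0 °C; then 1 M HCl
Reagents that add atoms: methylmagnesium bromide, C[Mg]Br
Why: Weinreb ketone synthesis: magnesium chelation holds the adduct until the quench, so only one methyl group (the future C3) is delivered.

Step 11
Reactants: 14 3,4,5-tris(benzyloxy)acetophenone
Product: 15 (E)-3,4,5-tris(benzyloxy)acetophenone oxime
Conditions: NH2OH·HCl, NaOAc, EtOH/H2O, reflux
Reagents that add atoms: hydroxylamine hydrochloride, NO.Cl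
Why: Oxime formation by condensation of the ketone with hydroxylamine; the C=N geometry is of no consequence because it is lost in the next step.

Step 12
Reactants: 15 (E)-3,4,5-tris(benzyloxy)acetophenone oxime
Product: 17 N-{1-[3,4,5-tris(benzyloxy)phenyl]vinyl}acetamide, via oxime acetate 16 (not isolated)
Conditions: Fe powder, Ac2O, AcOH, toluene, 70 °C
Reagents that add atoms: acetic anhydride, CC(=O)OC(C)=O
Why: Reductive acylation of a ketoxime: O-acetylation, cleavage of the N–O bond by zerovalent iron, N-acetylation and tautomerisation lead to the only possible enamide (terminal CH2), and benzyl ethers are inert to iron in acetic acid.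

Step 13
Reactants: 10 o-hydroxybenzhydrol; 17 N-{1-[3,4,5-tris(benzyloxy)phenyl]vinyl}acetamide
Product: 19 (4S)-2-acetamido-5,7-bis(benzyloxy)-2-[3,4,5-tris(benzyloxy)phenyl]-4-(3,5,7,3',4'-penta-O-benzylepicatechin-8-yl)chroman (C2 epimers), via o-quinone methide 18 (not isolated)
Conditions: (R)-3,3'-bis(2,4,6-triisopropylphenyl)-1,1'-binaphthalene-2,2'-diyl hydrogen phosphate (10 mol %), 17 (1.5 equiv), 4 Å molecular sieves, toluene, 0 °C to rt, argon
Reagents that add atoms: none
Why: The acid removes water from the hexa-oxygenated benzhydrol 10 to give 18, whose carbonyl oxygen remains hydrogen-bonded to the phosphate while the phosphoryl oxygen holds the N–H of 17; the enamide CH2 then attacks the methide carbon (C3–C4 bond), ring A regains aromaticity and its phenolic O1 adds to the developing N-acyliminium carbon (O1–C2 bond). The closest known reaction type is the chiral phosphoric acid catalysed conjugate addition–cyclisation (formal oxa-[4+2]) of N-acyl enamides with o-quinone methides released in situ from o-hydroxybenzhydrols, applied here to a methide aryl group that is doubly ortho-substituted and itself chiral. Ring C is the only ring closed, by 6-exo-trig attack of O1 on the C2=N bond or, equivalently, in one asynchronous [4+2] event. C4 is set as S by the catalyst, which covers one face of the planar methide carbon in the doubly hydrogen-bonded assembly and whose antipode is chosen to reinforce the bias of the twisted ring D with its epicatechin stereocentres, while the C2 aminal centre forms without control and is erased in step 14. The selectivity required is facial only: regiochemistry follows from the polarity of the partners, a single free phenol allows only one quinone methide, the pre-formed C4–C8 bond rules out 4→6 linkage and oligomerisation, and any facial leakage gives a diastereomer that chromatography removes. The donor oxygens make 18 long-lived rather than prone to dimerise, and the excess of a strong π nucleophile together with sieves against enamide hydrolysis offsets its low electrophilicity and crowding.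

Step 14
Reactants: 19 2-acetamidochroman
Product: 20 (4S)-5,7-bis(benzyloxy)-2-[3,4,5-tris(benzyloxy)phenyl]-4-(3,5,7,3',4'-penta-O-benzylepicatechin-8-yl)-4H-chromene (flav-2-ene)
Conditions: pyridinium p-toluenesulfonate (20 mol %), toluene, 50 °C, argon, dark
Reagents that add atoms: none
Why: Acid-catalysed E1 elimination of an N-acyl N,O-aminal: protonated acetamide leaves from the tertiary, O1- and ring-B-stabilised C2 and a C3 proton is lost to give the conjugated enol ether, the weak acid and exclusion of oxygen being chosen so that the C4–C8 bond, the C4–H bond and hence the 4S centre are not disturbed.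

Step 15
Reactants: 20 flav-2-ene
Product: 22 5,7,3',4',5'-penta-O-benzylgallocatechin-(4α→8)-3,5,7,3',4'-penta-O-benzylepicatechin (upper 2R,3S,4S with free 3-OH; lower 2R,3R), via C3 alkylborane 21 (not isolated)
Conditions: BH3·SMe2, THF, 0 °C to rt; then aq NaOH, 30% H2O2, 0 °C
Reagents that add atoms: hydrogen peroxide, OO
Why: Hydroboration–oxidation of a cyclic aryl enol ether, as established for 1-aryl glycals and simple flav-2-enes: O1 and ring B both polarise C2=C3 so that boron goes to C3, the syn addition takes place on the face opposite the pseudoaxial ring D substituent at C4, and oxidation with retention gives 2R,3S, the 2,3-trans-3,4-trans array.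

Step 16
Reactants: 22 deca-O-benzyl dimer
Product: 23 gallocatechin-(4α→8)-epicatechin (target)
Conditions: H2 (1 atm), Pd(OH)2/C, THF/MeOH/H2O, rt
Reagents that add atoms: none
Why: Catalytic hydrogenolysis of all ten benzyl ethers (nine aryl, one alkyl) under neutral conditions, which the C4–C8 bond, the C2–O1 bonds of rings C and F and all five stereocentres of benzylated flavan-3-ol dimers tolerate.

**Compound list**
1 | (−)-epicatechin | Oc1cc(O)c2c(c1)O[C@H](c1ccc(O)c(O)c1)[C@H](O)C2 | starting material
2 | 5,7,3',4'-tetra-O-benzylepicatechin | c1ccccc1COc1cc(OCc3ccccc3)c2c(c1)O[C@H](c1ccc(OCc3ccccc3)c(OCc3ccccc3)c1)[C@H](O)C2 | intermediate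
3 | 3,5,7,3',4'-penta-O-benzylepicatechin | c1ccccc1COc1cc(OCc3ccccc3)c2c(c1)O[C@H](c1ccc(OCc3ccccc3)c(OCc3ccccc3)c1)[C@H](OCc1ccccc1)C2 | intermediate
4 | 8-bromo-3,5,7,3',4'-penta-O-benzylepicatechin | Brc1c(OCc3ccccc3)cc(OCc3ccccc3)c2c1O[C@H](c1ccc(OCc3ccccc3)c(OCc3ccccc3)c1)[C@H](OCc1ccccc1)C2 | intermediate
5 | 2,4,6-trihydroxybenzaldehyde | O=Cc1c(O)cc(O)cc1O | starting material
6 | 2,4-bis(benzyloxy)-6-hydroxybenzaldehyde | O=Cc1c(O)cc(OCc2ccccc2)cc1OCc1ccccc1 | intermediate
7 | 2,4-bis(benzyloxy)-6-(tert-butyldimethylsilyloxy)benzaldehyde | O=Cc1c(O[Si](C)(C)C(C)(C)C)cc(OCc2ccccc2)cc1OCc1ccccc1 | intermediate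
8 | 8-lithio-3,5,7,3',4'-penta-O-benzylepicatechin (not isolated) | [Li]c1c(OCc3ccccc3)cc(OCc3ccccc3)c2c1O[C@H](c1ccc(OCc3ccccc3)c(OCc3ccccc3)c1)[C@H](OCc1ccccc1)C2 | intermediate
9 | silylated benzhydrol, carbinol epimers | OC(c1c(O[Si](C)(C)C(C)(C)C)cc(OCc2ccccc2)cc1OCc1ccccc1)c1c(OCc3ccccc3)cc(OCc3ccccc3)c2c1O[C@H](c1ccc(OCc3ccccc3)c(OCc3ccccc3)c1)[C@H](OCc1ccccc1)C2 | intermediate
10 | o-hydroxybenzhydrol with the C4–C8 bond, carbinol epimers | OC(c1c(O)cc(OCc2ccccc2)cc1OCc1ccccc1)c1c(OCc3ccccc3)cc(OCc3ccccc3)c2c1O[C@H](c1ccc(OCc3ccccc3)c(OCc3ccccc3)c1)[C@H](OCc1ccccc1)C2 | intermediate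
11 | methyl gallate | COC(=O)c1cc(O)c(O)c(O)c1 | starting material
12 | methyl 3,4,5-tris(benzyloxy)benzoate | COC(=O)c1cc(OCc2ccccc2)c(OCc2ccccc2)c(OCc2ccccc2)c1 | intermediate
13 | 3,4,5-tris(benzyloxy)-N-methoxy-N-methylbenzamide | CON(C)C(=O)c1cc(OCc2ccccc2)c(OCc2ccccc2)c(OCc2ccccc2)c1 | intermediate
14 | 3,4,5-tris(benzyloxy)acetophenone | CC(=O)c1cc(OCc2ccccc2)c(OCc2ccccc2)c(OCc2ccccc2)c1 | intermediate
15 | (E)-3,4,5-tris(benzyloxy)acetophenone oxime | C/C(=N\O)c1cc(OCc2ccccc2)c(OCc2ccccc2)c(OCc2ccccc2)c1 | intermediate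
16 | (E)-oxime O-acetate (not isolated) | C/C(=N\OC(C)=O)c1cc(OCc2ccccc2)c(OCc2ccccc2)c(OCc2ccccc2)c1 | intermediate
17 | N-{1-[3,4,5-tris(benzyloxy)phenyl]vinyl}acetamide | C=C(NC(C)=O)c1cc(OCc2ccccc2)c(OCc2ccccc2)c(OCc2ccccc2)c1 | intermediate
18 | o-quinone methide carrying the epicatechin-8-yl group, alkene geometry open (not isolated) | O=C1C=C(OCc2ccccc2)C=C(OCc2ccccc2)C1=Cc1c(OCc3ccccc3)cc(OCc3ccccc3)c2c1O[C@H](c1ccc(OCc3ccccc3)c(OCc3ccccc3)c1)[C@H](OCc1ccccc1)C2 | intermediate
19 | (4S)-2-acetamido-2,4-diarylchroman, C2 epimers | c1ccccc1COc1cc(OCc3ccccc3)c2c(c1)OC(NC(C)=O)(c1cc(OCc3ccccc3)c(OCc3ccccc3)c(OCc3ccccc3)c1)C[C@@H]2c1c(OCc3ccccc3)cc(OCc3ccccc3)c2c1O[C@H](c1ccc(OCc3ccccc3)c(OCc3ccccc3)c1)[C@H](OCc1ccccc1)C2 | intermediate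
20 | (4S)-4-(penta-O-benzylepicatechin-8-yl)flav-2-ene | c1ccccc1COc1cc(OCc3ccccc3)c2c(c1)OC(c1cc(OCc3ccccc3)c(OCc3ccccc3)c(OCc3ccccc3)c1)=C[C@@H]2c1c(OCc3ccccc3)cc(OCc3ccccc3)c2c1O[C@H](c1ccc(OCc3ccccc3)c(OCc3ccccc3)c1)[C@H](OCc1ccccc1)C2 | intermediate
21 | C3 alkylborane, boron trans to both neighbouring aryl groups (not isolated) | c1ccccc1COc1cc(OCc3ccccc3)c2c(c1)O[C@H](c1cc(OCc3ccccc3)c(OCc3ccccc3)c(OCc3ccccc3)c1)[C@@H](B)[C@@H]2c1c(OCc3ccccc3)cc(OCc3ccccc3)c2c1O[C@H](c1ccc(OCc3ccccc3)c(OCc3ccccc3)c1)[C@H](OCc1ccccc1)C2 | intermediate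
22 | deca-O-benzyl gallocatechin-(4α→8)-epicatechin, upper 3-OH free | c1ccccc1COc1cc(OCc3ccccc3)c2c(c1)O[C@H](c1cc(OCc3ccccc3)c(OCc3ccccc3)c(OCc3ccccc3)c1)[C@@H](O)[C@@H]2c1c(OCc3ccccc3)cc(OCc3ccccc3)c2c1O[C@H](c1ccc(OCc3ccccc3)c(OCc3ccccc3)c1)[C@H](OCc1ccccc1)C2 | intermediate
23 | gallocatechin-(4α→8)-epicatechin | Oc1cc(O)c2c(c1)O[C@H](c1cc(O)c(O)c(O)c1)[C@@H](O)[C@@H]2c1c(O)cc(O)c2c1O[C@H](c1ccc(O)c(O)c1)[C@H](O)C2 | target

**Step count**
Total steps: 16.
Longest linear sequence: 9 steps (1, 2, 3, 6, 7, 13, 14, 15, 16). The methyl gallate branch (8 to 12, then 13 to 16) is equally long.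

**Steps most likely to fail**

Step 13.
- Risk: the methide carbon lies between two doubly ortho-oxygenated rings and is strongly donor-stabilised, so C–C bond formation may be slower than hydrolysis of the enamide. Facial selectivity may also erode, because both methide geometries are accessible and the heavily benzylated ring D may not fit the catalyst pocket.
- Fallback: the known cationic flavan-4-yl coupling, which sets out from 3 and returns to the route at 22. Commercial (+)-gallocatechin is benzylated on its five phenols (BnBr, K2CO3, DMF) to penta-O-benzylgallocatechin F1. Oxidation at C4 with DDQ in the presence of 2-ethoxyethanol gives the 4-(2-ethoxyethoxy) ether F2, and acetylation (Ac2O, pyridine) gives the 3-O-acetate F3. TMSOTf in CH2Cl2 at −78 °C ionises F3 at C4, and an excess of 3 attacks through C8 from the face opposite the 3-acetoxy group to give the 3,4-trans 3-O-acetyl dimer F4. Methanolysis (K2CO3, MeOH/THF) frees the upper 3-OH and delivers 22.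

Step 14.
- Risk: acid may trigger heterolysis of the C4–C8 bond, which is driven by the aromaticity of the flavylium ion that would be released. That would scramble C4 or cost the lower unit. Traces of oxygen may also dehydrogenate C4–H.
- Fallback: the flavene is reached without any acid treatment of a C4-arylated compound, by nucleophilic addition to a flavylium salt. This path sets out from 6, 14 and 4 and returns at 20. Aldehyde 6 and ketone 14 are condensed with HBF4·OEt2 in AcOH/EtOAc (the classical aldol–cyclodehydration route to flavylium salts) to give penta-O-benzylflavylium tetrafluoroborate F5. Aryllithium 8, made from 4 as in step 6, is transmetallated with MgBr2·OEt2 to the arylmagnesium bromide F6 and added to a suspension of F5 in THF at −78 °C. Attack at the unsubstituted C4 rather than the aryl-bearing C2 should give 20 together with its C4 epimer F7. The two are diastereomers because of the epicatechin unit and are separated by chromatography.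

Step 15.
- Risk: the β-aryloxy organoborane may fragment by boron–oxygen elimination with opening of ring C. The hindered trisubstituted alkene may take up borane sluggishly or with incomplete facial bias.
- Fallback: enol ether epoxidation followed by aluminium-directed syn reductive opening, known for cyclic enol ethers and glycal epoxides, which sets out from 20 and returns at 22. Dimethyldioxirane in acetone/CH2Cl2 at −78 °C should epoxidise C2=C3 on the face away from ring D to give the 2,3-epoxyflavan F8, which is treated in the same flask with i-Bu2AlH at −78 °C. Aluminium binds the epoxide oxygen, the C2–O bond ionises with help from O1 and ring B, and hydride is delivered from the same face. H at C2 thus ends up cis to the C3 oxygen, which is the 2,3-trans-3,4-trans array of 22.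

**Further compounds**
F1 | step 13 | 5,7,3',4',5'-penta-O-benzyl-(+)-gallocatechin (2R,3S) | c1ccccc1COc1cc(OCc3ccccc3)c2c(c1)O[C@H](c1cc(OCc3ccccc3)c(OCc3ccccc3)c(OCc3ccccc3)c1)[C@@H](O)C2
F2 | step 13 | (2R,3S,4S)-4-(2-ethoxyethoxy)-5,7,3',4',5'-penta-O-benzylgallocatechin | c1ccccc1COc1cc(OCc3ccccc3)c2c(c1)O[C@H](c1cc(OCc3ccccc3)c(OCc3ccccc3)c(OCc3ccccc3)c1)[C@@H](O)[C@H]2OCCOCC
F3 | step 13 | 3-O-acetate of F2 | c1ccccc1COc1cc(OCc3ccccc3)c2c(c1)O[C@H](c1cc(OCc3ccccc3)c(OCc3ccccc3)c(OCc3ccccc3)c1)[C@@H](OC(C)=O)[C@H]2OCCOCC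
F4 | step 13 | 3-O-acetyl-deca-O-benzyl gallocatechin-(4α→8)-epicatechin | c1ccccc1COc1cc(OCc3ccccc3)c2c(c1)O[C@H](c1cc(OCc3ccccc3)c(OCc3ccccc3)c(OCc3ccccc3)c1)[C@@H](OC(C)=O)[C@@H]2c1c(OCc3ccccc3)cc(OCc3ccccc3)c2c1O[C@H](c1ccc(OCc3ccccc3)c(OCc3ccccc3)c1)[C@H](OCc1ccccc1)C2
F5 | step 14 | 5,7-bis(benzyloxy)-2-[3,4,5-tris(benzyloxy)phenyl]chromenylium tetrafluoroborate | c1ccccc1COc1cc(OCc2ccccc2)c2ccc(-c3cc(OCc4ccccc4)c(OCc4ccccc4)c(OCc4ccccc4)c3)[o+]c2c1.F[B-](F)(F)F
F6 | step 14 | (3,5,7,3',4'-penta-O-benzylepicatechin-8-yl)magnesium bromide | Br[Mg]c1c(OCc3ccccc3)cc(OCc3ccccc3)c2c1O[C@H](c1ccc(OCc3ccccc3)c(OCc3ccccc3)c1)[C@H](OCc1ccccc1)C2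
F7 | step 14 | (4R) epimer of flav-2-ene 20 | c1ccccc1COc1cc(OCc3ccccc3)c2c(c1)OC(c1cc(OCc3ccccc3)c(OCc3ccccc3)c(OCc3ccccc3)c1)=C[C@H]2c1c(OCc3ccccc3)cc(OCc3ccccc3)c2c1O[C@H](c1ccc(OCc3ccccc3)c(OCc3ccccc3)c1)[C@H](OCc1ccccc1)C2
F8 | step 15 | 2,3-epoxyflavan, epoxide oxygen trans to ring D at C4 | c1ccccc1COc1cc(OCc3ccccc3)c2c(c1)O[C@@]3(c1cc(OCc4ccccc4)c(OCc4ccccc4)c(OCc4ccccc4)c1)O[C@H]3[C@@H]2c1c(OCc3ccccc3)cc(OCc3ccccc3)c2c1O[C@H](c1ccc(OCc3ccccc3)c(OCc3ccccc3)c1)[C@H](OCc1ccccc1)C2
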